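**Retrosynthetic overview**

1. Target 28 is a 5,10-cis-fused labdane-type butenolide. The butenolide is attached late by B-alkyl Suzuki–Miyaura coupling (C12–C13), the exocyclic C8=C17 alkene comes from reductive 1,3-transposition of a ring B C7=C8/C17–OH allylic alcohol, and the C20 methyl comes from an angular formyl group.
2. Ring B is thereby a cyclohexene, and a Diels–Alder disconnection across C5–C6 and C9–C10 gives the ring A enal 9 (dienophile C5=C10, C20 = CHO) and the triene 15 (C6=C7–C8(C17)=C9–C11=C12).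
3. Enabling feature: in ring B, H5 and the C20 substituent on C10 are cis and the C9 side chain is cis to C20. This is the suprafacial, endo pattern left when a four-carbon diene (C6–C9) adds to the C5=C10 double bond of a ring A cyclohexene, and sp2 C8 can take the cycloadduct's double bond after transposition.
4. Enal 9 comes from pentaerythritol monoacetonide 1 (its central carbon becomes C4): Krische allylation sets C3 and hydroformylation/aldol condensation closes ring A. Triene 15 comes from propargyl alcohol by carbomagnesiation/Kumada coupling.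
5. Ring order: ring A (aldol condensation), then ring B (Diels–Alder, which sets C5, C9 and C10 from C3), then the preformed butenolide ring is coupled on.

Key step: step 9

Remark: the SMILES is read as written, i.e. a cis-fused decalin with (3R,5R,9R,10S) configuration; locants C1–C20 in names follow labdane numbering (C17 on C8, C18/C19 on C4, C20 on C10), and the CIP descriptors and SMILES, not the parent name, define configuration.

**Route**

Step 1
Reactants: 1 (2,2-dimethyl-1,3-dioxane-5,5-diyl)dimethanol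
Product: 2 {5-[(4-methoxybenzyl)oxymethyl]-2,2-dimethyl-1,3-dioxan-5-yl}methanol
Conditions: NaH (1.0 equiv), THF/DMF, 0 °C; then 4-methoxybenzyl chloride, Bu4NI (cat.), rt
Reagents that add atoms: 4-methoxybenzyl chloride, COc1ccc(CCl)cc1
Why: Williamson etherification of the monosodium alkoxide of a symmetrical diol should stop mainly at the mono-ether, leaving one CH2OH arm as the future C3 and masking the other as the future C5.

Step 2
Reactants: 2 {5-[(4-methoxybenzyl)oxymethyl]-2,2-dimethyl-1,3-dioxan-5-yl}methanol; 3 allyl acetate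
Product: 4 (1R)-1-{5-[(4-methoxybenzyl)oxymethyl]-2,2-dimethyl-1,3-dioxan-5-yl}but-3-en-1-ol
Conditions: [Ir(cod)Cl]2 (2.5 mol%), Cl,MeO-BIPHEP (5 mol%, enantiomer giving the 1R alcohol), Cs2CO3 (20 mol%), 4-chloro-3-nitrobenzoic acid (10 mol%), THF, 100 °C, sealed tube
Reagents that add atoms: none
Why: Krische allylation: transfer hydrogenation oxidises the neopentyl alcohol to the aldehyde in situ and the chiral catalyst formed from [Ir(cod)Cl]2 and the bisphosphine transfers the allyl group to one carbonyl face, so the ligand sets the C3 carbinol centre (R).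

Step 3
Reactants: 4 (1R)-1-{5-[(4-methoxybenzyl)oxymethyl]-2,2-dimethyl-1,3-dioxan-5-yl}but-3-en-1-ol
Product: 5 tert-butyl{[(1R)-1-{5-[(4-methoxybenzyl)oxymethyl]-2,2-dimethyl-1,3-dioxan-5-yl}but-3-en-1-yl]oxy}dimethylsilane
Conditions: TBSOTf, 2,6-lutidine, CH2Cl2, −78 → 0 °C
Reagents that add atoms: tert-butyldimethylsilyl trifluoromethanesulfonate, CC(C)(C)[Si](C)(C)OS(=O)(=O)C(F)(F)F
Why: Silylation with the silyl triflate is the standard way to protect a hindered secondary alcohol, and it blocks retro-aldol cleavage once C5 becomes an aldehyde.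

Step 4
Reactants: 5 tert-butyl{[(1R)-1-{5-[(4-methoxybenzyl)oxymethyl]-2,2-dimethyl-1,3-dioxan-5-yl}but-3-en-1-yl]oxy}dimethylsilane
Product: 6 {5-[(1R)-1-(tert-butyldimethylsilyloxy)but-3-en-1-yl]-2,2-dimethyl-1,3-dioxan-5-yl}methanol
Conditions: DDQ, CH2Cl2/pH 7 buffer, 0 °C → rt
Reagents that add atoms: none
Why: Oxidative cleavage of the 4-methoxybenzyl ether is orthogonal to the silyl ether, the acetonide and the terminal alkene.

Step 5
Reactants: 6 {5-[(1R)-1-(tert-butyldimethylsilyloxy)but-3-en-1-yl]-2,2-dimethyl-1,3-dioxan-5-yl}methanol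
Product: 7 5-[(1R)-1-(tert-butyldimethylsilyloxy)but-3-en-1-yl]-2,2-dimethyl-1,3-dioxane-5-carbaldehyde
Conditions: Dess–Martin periodinane, pyridine, CH2Cl2, rt
Reagents that add atoms: none
Why: Dess–Martin oxidation of a neopentyl primary alcohol should give the non-enolisable aldehyde (future C5) without touching the alkene or the acetal.

Step 6
Reactants: 7 5-[(1R)-1-(tert-butyldimethylsilyloxy)but-3-en-1-yl]-2,2-dimethyl-1,3-dioxane-5-carbaldehyde
Product: 9 (11R)-11-(tert-butyldimethylsilyloxy)-3,3-dimethyl-2,4-dioxaspiro[5.5]undec-7-ene-8-carbaldehyde, via dialdehyde 8 (not isolated)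
Conditions: Rh(acac)(CO)2 (1 mol%), Xantphos (2 mol%), CO/H2 (1:1, 10 bar), toluene, 70 °C; then Bn2NH·CF3CO2H (20 mol%), 50 °C
Reagents that add atoms: carbon monoxide, [C-]#[O+]
Why: Linear-selective hydroformylation of the terminal alkene gives a 1,7-dialdehyde in which only the new aldehyde is enolisable, so the amine-salt-catalysed intramolecular aldol condensation can only close the six-membered ring A enal with the C5=C10 double bond.

Step 7
Reactants: 10 prop-2-yn-1-ol; 11 vinylmagnesium chloride (CH2=CHMgCl); 12 bromoethene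
Product: 14 (2Z)-2-ethenylpenta-2,4-dien-1-ol, via magnesacycle 13 (not isolated)
Conditions: 11 (3 equiv), THF/toluene, 70 °C; then 12 (excess), Pd(PPh3)4 (5 mol%), 25 → 50 °C; H2O work-up
Reagents that add atoms: none
Why: Anti-carbomagnesiation of the propargylic alkoxide puts the first vinyl group on the carbon next to CH2O and magnesium cis to the CH2O arm in a five-membered chelate, and Kumada coupling with retention then places the second vinyl group cis to CH2O, which fixes the 2Z geometry.

Step 8
Reactants: 14 (2Z)-2-ethenylpenta-2,4-dien-1-ol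
Product: 15 tert-butyl{[(2Z)-2-ethenylpenta-2,4-dien-1-yl]oxy}dimethylsilane
Conditions: TBSCl, imidazole, CH2Cl2, 0 °C
Reagents that add atoms: tert-butyldimethylsilyl chloride, CC(C)(C)[Si](C)(C)Cl
Why: Standard silylation of a primary allylic alcohol gives a less volatile triene whose oxygen does not consume the Lewis acid of the next step.

Step 9
Reactants: 9 (11R)-11-(tert-butyldimethylsilyloxy)-3,3-dimethyl-2,4-dioxaspiro[5.5]undec-7-ene-8-carbaldehyde; 15 tert-butyl{[(2Z)-2-ethenylpenta-2,4-dien-1-yl]oxy}dimethylsilane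
Product: 16 (3R,5S,9R,10S)-3,17-bis(tert-butyldimethylsilyloxy)-18,19-isopropylidenedioxy-13,14,15,16-tetranorlabda-7,11-dien-20-al
Conditions: Me2AlCl (1.5 equiv), 15 (2 equiv), CH2Cl2, −78 → −30 °C; H2O quench
Reagents that add atoms: none
Why: Coordination of Me2AlCl to the formyl oxygen lowers the LUMO of the ring A enal, and the s-cis C6=C7–C8=C9 unit of 15 adds in a concerted but asynchronous normal-demand [4+2] cycloaddition with the C5–C6 bond leading; the closest known reaction type is the Lewis-acid-promoted Diels–Alder reaction of cyclohex-1-enecarbaldehydes with 1,2-disubstituted dienes, which gives cis-fused decalins carrying an angular formyl group. Ring B is closed by this intermolecular [4π+2π] cycloaddition, both σ-bonds forming suprafacially on one face of C5=C10, so H5 and the C20 formyl group are necessarily cis. C9 is set by the endo transition state (formyl group under C7–C8, ring A exo) together with the vinyl group on C9 being trans to C7 across C8=C9 ("outside"), which places the vinyl group cis to C20. The facial sense follows from C3: in the half-chair with the 3-silyloxy group equatorial, the pseudoaxial CH2O arm of the spiro acetonide lies on the same side as O3 and shields that face at C5, so the diene should add to the opposite face, trans to O3. The regioselectivity needed (C6 to the β-carbon C5, C9 to C10) is secured by the largest HOMO coefficient and lowest steric demand at the unsubstituted terminus C6 of the hexatriene and by pentadienyl-type stabilisation of developing charge over C7–C8–C9–C11–C12. Periselectivity is secured because the other diene unit (C8=C9–C11=C12) carries a cis-disposed CH2OTBS group at its C8 terminus and cannot reach a reactive s-cis geometry.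

Step 10
Reactants: 16 (3R,5S,9R,10S)-3,17-bis(tert-butyldimethylsilyloxy)-18,19-isopropylidenedioxy-13,14,15,16-tetranorlabda-7,11-dien-20-al
Product: 17 (3R,5R,9S,10S)-3,17-bis(tert-butyldimethylsilyloxy)-18,19-isopropylidenedioxy-13,14,15,16-tetranorlabda-7,11-dien-20-al 4-methylbenzenesulfonylhydrazone
Conditions: TsNHNH2, MgSO4, THF, 45 °C
Reagents that add atoms: 4-methylbenzenesulfonohydrazide, Cc1ccc(cc1)S(=O)(=O)NN
Why: Condensation of an aldehyde with tosylhydrazide is reliable even at a neopentyl position and needs no acid or base that would endanger the silyl ethers, the acetonide or the skipped diene.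

Step 11
Reactants: 17 (3R,5R,9S,10S)-3,17-bis(tert-butyldimethylsilyloxy)-18,19-isopropylidenedioxy-13,14,15,16-tetranorlabda-7,11-dien-20-al 4-methylbenzenesulfonylhydrazone
Product: 20 (3R,5R,9S,10R)-3,17-bis(tert-butyldimethylsilyloxy)-18,19-isopropylidenedioxy-13,14,15,16-tetranorlabda-7,11-diene, via N-borylhydrazine 18 (not isolated), via alkyldiazene 19 (not isolated)
Conditions: catecholborane (3 equiv), CHCl3, 0 °C; then NaOAc·3H2O, 60 °C
Reagents that add atoms: none
Why: Catecholborane reduction of a tosylhydrazone is a mild Wolff–Kishner-type deoxygenation: hydride adds to C=N, acetate triggers loss of sulfinate and the diazene loses N2 to leave the C20 methyl group, without the strong base that would conjugate the doubly allylic C9–H system.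

Step 12
Reactants: 20 (3R,5R,9S,10R)-3,17-bis(tert-butyldimethylsilyloxy)-18,19-isopropylidenedioxy-13,14,15,16-tetranorlabda-7,11-diene
Product: 21 (3R,5R,9S,10R)-18,19-isopropylidenedioxy-13,14,15,16-tetranorlabda-7,11-diene-3,17-diol
Conditions: Bu4NF (4 equiv), THF, rt → 50 °C
Reagents that add atoms: none
Why: Fluoride cleaves both silyl ethers while the acetonide stays, and doing this before the base-sensitive butenolide is present avoids exposing it to fluoride.

Step 13
Reactants: 21 (3R,5R,9S,10R)-18,19-isopropylidenedioxy-13,14,15,16-tetranorlabda-7,11-diene-3,17-diol; 22 3-bromofuran-2(5H)-one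
Product: 24 (3R,5R,9S,10S)-3,17-dihydroxy-18,19-isopropylidenedioxylabda-7,13-dien-16,15-olide, via alkylborane 23 (not isolated)
Conditions: 9-BBN (3.5 equiv), THF, 0 °C → rt; then 22, PdCl2(dppf) (5 mol%), AsPh3 (10 mol%), aq. K3PO4, DMF, rt
Reagents that add atoms: none
Why: 9-BBN hydroborates only the monosubstituted vinyl group (anti-Markovnikov, leaving the trisubstituted C7=C8 alkene), and B-alkyl Suzuki–Miyaura coupling of the primary alkylborane with the α-bromo-α,β-unsaturated lactone forms C12–C13 and delivers the butenolide intact; any O-borinate formed at the hydroxyls is hydrolysed in the basic aqueous medium.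

Step 14
Reactants: 24 (3R,5R,9S,10S)-3,17-dihydroxy-18,19-isopropylidenedioxylabda-7,13-dien-16,15-olide
Product: 27 (3R,5R,9R,10S)-3-hydroxy-18,19-isopropylidenedioxylabda-8(17),13-dien-16,15-olide, via sulfonylhydrazine 25 (not isolated), via allylic diazene 26 (not isolated)
Conditions: PPh3, DEAD, 2-nitrobenzenesulfonylhydrazide, N-methylmorpholine, −30 °C; then 23 °C
Reagents that add atoms: none
Why: Mitsunobu displacement of the primary allylic alcohol by the arenesulfonylhydrazide, loss of sulfinic acid and retro-ene loss of N2 from the allylic diazene deliver hydrogen to C7 and move the double bond to the exocyclic C8=C17 position; the secondary C3–OH next to the quaternary C4 is too hindered to react.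

Step 15
Reactants: 27 (3R,5R,9R,10S)-3-hydroxy-18,19-isopropylidenedioxylabda-8(17),13-dien-16,15-olide
Product: 28 (3R,5R,9R,10S)-3,18,19-trihydroxylabda-8(17),13-dien-16,15-olide
Conditions: AcOH/H2O (4:1), 40 °C
Reagents that add atoms: none
Why: Mild aqueous acid hydrolyses the isopropylidene acetal of the 1,3-diol without isomerising the exocyclic alkene or opening the butenolide.

**Compound list**

1 | (2,2-dimethyl-1,3-dioxane-5,5-diyl)dimethanol | CC1(C)OCC(CO)(CO)CO1 | starting material
2 | {5-[(4-methoxybenzyl)oxymethyl]-2,2-dimethyl-1,3-dioxan-5-yl}methanol | COc1ccc(COCC2(CO)COC(C)(C)OC2)cc1 | intermediate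
3 | allyl acetate | C=CCOC(C)=O | starting material
4 | (1R)-1-{5-[(4-methoxybenzyl)oxymethyl]-2,2-dimethyl-1,3-dioxan-5-yl}but-3-en-1-ol | COc1ccc(COCC2(COC(C)(C)OC2)[C@H](O)CC=C)cc1 | intermediate
5 | tert-butyldimethylsilyl ether of 4 (1R) | COc1ccc(COCC2(COC(C)(C)OC2)[C@H](O[Si](C)(C)C(C)(C)C)CC=C)cc1 | intermediate
6 | {5-[(1R)-1-(tert-butyldimethylsilyloxy)but-3-en-1-yl]-2,2-dimethyl-1,3-dioxan-5-yl}methanol | OCC1(COC(C)(C)OC1)[C@H](O[Si](C)(C)C(C)(C)C)CC=C | intermediate
7 | 5-[(1R)-1-(tert-butyldimethylsilyloxy)but-3-en-1-yl]-2,2-dimethyl-1,3-dioxane-5-carbaldehyde | O=CC1(COC(C)(C)OC1)[C@H](O[Si](C)(C)C(C)(C)C)CC=C | intermediate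
8 | 5-[(1R)-1-(tert-butyldimethylsilyloxy)-5-oxopentyl]-2,2-dimethyl-1,3-dioxane-5-carbaldehyde | O=CC1(COC(C)(C)OC1)[C@H](O[Si](C)(C)C(C)(C)C)CCCC=O | intermediate
9 | (11R)-11-(tert-butyldimethylsilyloxy)-3,3-dimethyl-2,4-dioxaspiro[5.5]undec-7-ene-8-carbaldehyde (ring A enal; C5=C10, C20 formyl) | O=CC1=CC2(COC(C)(C)OC2)[C@H](O[Si](C)(C)C(C)(C)C)CC1 | intermediate
10 | prop-2-yn-1-ol | C#CCO | starting material
11 | vinylmagnesium chloride | C=C[Mg]Cl | starting material
12 | bromoethene | C=CBr | starting material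
13 | 4-ethenyl-2,5-dihydro-1,2-oxamagnesole (cyclic alkenylmagnesium alkoxide) | C=CC1=C[Mg]OC1 | intermediate
14 | (2Z)-2-ethenylpenta-2,4-dien-1-ol | OC/C(C=C)=C\C=C | intermediate
15 | tert-butyl{[(2Z)-2-ethenylpenta-2,4-dien-1-yl]oxy}dimethylsilane | CC(C)(C)[Si](C)(C)OC/C(C=C)=C\C=C | intermediate
16 | (3R,5S,9R,10S)-3,17-bis(tert-butyldimethylsilyloxy)-18,19-isopropylidenedioxy-13,14,15,16-tetranorlabda-7,11-dien-20-al (cis-fused; CHO, H5, O3 and the C9 vinyl group on one face) | CC(C)(C)[Si](C)(C)OCC1=CC[C@H]2C3(COC(C)(C)OC3)[C@H](O[Si](C)(C)C(C)(C)C)CC[C@@]2(C=O)[C@@H]1C=C | intermediate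
17 | 4-methylbenzenesulfonylhydrazone of 16 (3R,5R,9S,10S) | CC(C)(C)[Si](C)(C)OCC1=CC[C@H]2C3(COC(C)(C)OC3)[C@H](O[Si](C)(C)C(C)(C)C)CC[C@@]2(/C=N/NS(=O)(=O)c4ccc(C)cc4)[C@@H]1C=C | intermediate
18 | C20 N-(1,3,2-benzodioxaborol-2-yl)-N'-tosylhydrazine (configuration as in 17) | CC(C)(C)[Si](C)(C)OCC1=CC[C@H]2C3(COC(C)(C)OC3)[C@H](O[Si](C)(C)C(C)(C)C)CC[C@@]2(CN(NS(=O)(=O)c4ccc(C)cc4)B5Oc6ccccc6O5)[C@@H]1C=C | intermediate
19 | C20 monoalkyl diazene (configuration as in 17) | CC(C)(C)[Si](C)(C)OCC1=CC[C@H]2C3(COC(C)(C)OC3)[C@H](O[Si](C)(C)C(C)(C)C)CC[C@@]2(CN=N)[C@@H]1C=C | intermediate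
20 | (3R,5R,9S,10R)-3,17-bis(tert-butyldimethylsilyloxy)-18,19-isopropylidenedioxy-13,14,15,16-tetranorlabda-7,11-diene | CC(C)(C)[Si](C)(C)OCC1=CC[C@H]2C3(COC(C)(C)OC3)[C@H](O[Si](C)(C)C(C)(C)C)CC[C@@]2(C)[C@@H]1C=C | intermediate
21 | (3R,5R,9S,10R)-18,19-isopropylidenedioxy-13,14,15,16-tetranorlabda-7,11-diene-3,17-diol | OCC1=CC[C@H]2C3(COC(C)(C)OC3)[C@H](O)CC[C@@]2(C)[C@@H]1C=C | intermediate
22 | 3-bromofuran-2(5H)-one | O=C1OCC=C1Br | starting material
23 | 12-(9-borabicyclo[3.3.1]nonan-9-yl)-11,12-dihydro derivative of 21 (3R,5R,9S,10S) | OCC1=CC[C@H]2C3(COC(C)(C)OC3)[C@H](O)CC[C@@]2(C)[C@@H]1CCB4C5CCCC4CCC5 | intermediate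
24 | (3R,5R,9S,10S)-3,17-dihydroxy-18,19-isopropylidenedioxylabda-7,13-dien-16,15-olide | OCC1=CC[C@H]2C3(COC(C)(C)OC3)[C@H](O)CC[C@@]2(C)[C@@H]1CCC4=CCOC4=O | intermediate
25 | 17-[1-(2-nitrophenylsulfonyl)hydrazin-1-yl]-17-deoxy derivative of 24 | NN(CC1=CC[C@H]2C3(COC(C)(C)OC3)[C@H](O)CC[C@@]2(C)[C@@H]1CCC4=CCOC4=O)S(=O)(=O)c5ccccc5[N+](=O)[O-] | intermediate
26 | 17-diazenyl-17-deoxy derivative of 24 (allylic monoalkyl diazene) | N=NCC1=CC[C@H]2C3(COC(C)(C)OC3)[C@H](O)CC[C@@]2(C)[C@@H]1CCC4=CCOC4=O | intermediate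
27 | (3R,5R,9R,10S)-3-hydroxy-18,19-isopropylidenedioxylabda-8(17),13-dien-16,15-olide | C=C1CC[C@H]2C3(COC(C)(C)OC3)[C@H](O)CC[C@@]2(C)[C@@H]1CCC4=CCOC4=O | intermediate
28 | (3R,5R,9R,10S)-3,18,19-trihydroxylabda-8(17),13-dien-16,15-olide = 3-{2-[(1R,4aR,6R,8aS)-6-hydroxy-5,5-bis(hydroxymethyl)-8a-methyl-2-methylidenedecahydronaphthalen-1-yl]ethyl}furan-2(5H)-one | C=C1CC[C@H]2C(CO)(CO)[C@H](O)CC[C@@]2(C)[C@@H]1CCC1=CCOC1=O | target

**Step count and risks**

Total step count: 15. Longest linear sequence: 13 steps (steps 1–6 and 9–15); steps 7–8 form the second branch.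

Steps most likely to fail, riskiest first:

Step 9 (Diels–Alder). The enal is trisubstituted and its β-carbon sits next to the spiro quaternary C4, so cycloaddition may be slower than Lewis-acid-induced oligomerisation of the triene, and facial or endo selectivity may erode. Fallback with a different activation mode: from 9, acetalisation with 1,2-bis(trimethylsilyloxy)ethane and catalytic TMSOTf (CH2Cl2, −78 °C) would give the ethylene acetal F1. With catalytic TfOH at −78 °C, F1 ionises to an alkenyl-dioxolanylium ion, a much stronger dienophile, and its cationic Diels–Alder reaction with 15 should give the adduct acetal F2 under the same facial and endo control. Acetal exchange (PPTS, wet acetone, which keeps the isopropylidene group in place) returns to 16.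

Step 13 (hydroboration/B-alkyl Suzuki–Miyaura coupling). Transmetallation of the hindered alkylborane may be slow, allowing protodeboronation or β-hydride elimination, and the bromobutenolide may be opened or isomerised by the aqueous base. Fallback that builds the butenolide by enolate alkylation: from 20, hydroboration with 9-BBN and iodinolysis (I2, NaOMe, MeOH) would give the primary iodide F3. Alkylation of the lithium enolate of 3-(phenylsulfanyl)oxolan-2-one (LiN(iPr)2, THF/HMPA, −78 → 0 °C) with F3 would give the α-alkyl-α-phenylsulfanyl lactone F4. Oxidation with mCPBA (1 equiv, −78 °C) would give the sulfoxide F5, and thermal syn-elimination (toluene, 110 °C) into the ring should give the bis-silylated butenolide F6. HF·pyridine in THF then removes both silyl groups and returns to 24.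

Step 11 (hydrazone reduction). Hydride delivery to the neopentyl C=N bond may be slow, allowing hydroboration of the vinyl group by excess catecholborane or incomplete breakdown of the hydrazine. Fallback by radical deoxygenation: from 16, NaBH4 (MeOH, 0 °C) would give the neopentyl alcohol F7, and NaH, CS2 then MeI would give the S-methyl xanthate F8. Barton–McCombie deoxygenation (Bu3SnH, AIBN, xylene, 140 °C) returns to 20.

Further compounds
F1 | step 9 | (11R)-11-(tert-butyldimethylsilyloxy)-8-(1,3-dioxolan-2-yl)-3,3-dimethyl-2,4-dioxaspiro[5.5]undec-7-ene | O1CCOC1C2=CC3(COC(C)(C)OC3)[C@H](O[Si](C)(C)C(C)(C)C)CC2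
F2 | step 9 | C20 ethylene acetal of 16 | CC(C)(C)[Si](C)(C)OCC1=CC[C@H]2C3(COC(C)(C)OC3)[C@H](O[Si](C)(C)C(C)(C)C)CC[C@@]2(C4OCCO4)[C@@H]1C=C
F3 | step 13 | 12-iodo-11,12-dihydro derivative of 20 | CC(C)(C)[Si](C)(C)OCC1=CC[C@H]2C3(COC(C)(C)OC3)[C@H](O[Si](C)(C)C(C)(C)C)CC[C@@]2(C)[C@@H]1CCI
F4 | step 13 | 3,17-bis(tert-butyldimethylsilyloxy)-18,19-isopropylidenedioxy-13-(phenylsulfanyl)labd-7-en-16,15-olide (C13 epimers) | CC(C)(C)[Si](C)(C)OCC1=CC[C@H]2C3(COC(C)(C)OC3)[C@H](O[Si](C)(C)C(C)(C)C)CC[C@@]2(C)[C@@H]1CCC4(Sc5ccccc5)CCOC4=O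
F5 | step 13 | S-oxide of F4 | CC(C)(C)[Si](C)(C)OCC1=CC[C@H]2C3(COC(C)(C)OC3)[C@H](O[Si](C)(C)C(C)(C)C)CC[C@@]2(C)[C@@H]1CCC4(S(=O)c5ccccc5)CCOC4=O
F6 | step 13 | 3,17-bis(tert-butyldimethylsilyloxy)-18,19-isopropylidenedioxylabda-7,13-dien-16,15-olide | CC(C)(C)[Si](C)(C)OCC1=CC[C@H]2C3(COC(C)(C)OC3)[C@H](O[Si](C)(C)C(C)(C)C)CC[C@@]2(C)[C@@H]1CCC4=CCOC4=O
F7 | step 11 | C20 primary alcohol from 16 | CC(C)(C)[Si](C)(C)OCC1=CC[C@H]2C3(COC(C)(C)OC3)[C@H](O[Si](C)(C)C(C)(C)C)CC[C@@]2(CO)[C@@H]1C=C
F8 | step 11 | O-(C20) S-methyl xanthate of F7 | CC(C)(C)[Si](C)(C)OCC1=CC[C@H]2C3(COC(C)(C)OC3)[C@H](O[Si](C)(C)C(C)(C)C)CC[C@@]2(COC(=S)SC)[C@@H]1C=C
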